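## Retrosynthetic overview

1. The target comes from its 5-O-silyl methyl ester by ester hydrolysis and desilylation.
2. That bicycle is made in one flask from an acyclic (R)-2-silyloxy-5-oxohexanoate and a cis-epoxy triflate: enolate alkylation makes the C3–C3a bond, a Dieckmann-type Claisen closes ring B (cyclohexenone) first, and 5-exo opening of the epoxide with inversion then closes ring A (dihydrofuran).
3. The epoxy triflate comes from Sharpless epoxidation of a (Z)-allylic alcohol built from neryl acetate (SeO2 oxidation, allyl coupling, cross-metathesis with methyl methacrylate).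
4. The keto ester comes from methyl (R)-glycidate, which supplies the ring carbinol centre (cuprate opening, silylation, ozonolysis).

Assumption: the SMILES is read as 2S (dihydrofuran carbon), 10S (side-chain carbinol), 5R (ring carbinol) and 2E,6E alkenes; this pair of side-chain centres corresponds to anti opening of a cis (Z-derived) epoxide, so a neryl precursor is used.

## Route

Step 1
Reactants: 1 neryl acetate, (2Z)-3,7-dimethylocta-2,6-dien-1-yl acetate
Product: 2 (2Z,6E)-8-hydroxy-3,7-dimethylocta-2,6-dien-1-yl acetate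
Conditions: SeO2 (10 mol%), t-BuOOH, salicylic acid (10 mol%), CH2Cl2, rt
Reagents that add atoms: tert-butyl hydroperoxide, CC(C)(C)OO (oxygen relayed through SeO2)
Why: Sharpless catalytic SeO2 allylic oxidation (ene reaction then [2,3]-sigmatropic shift) hydroxylates the (E)-methyl group of the electron-rich terminal alkene with retention of E geometry, while the 2,3-alkene is deactivated by the allylic acetate.

Step 2
Reactants: 2 (2Z,6E)-8-hydroxy-3,7-dimethylocta-2,6-dien-1-yl acetate
Product: 3 (2Z,6E)-8-bromo-3,7-dimethylocta-2,6-dien-1-yl acetate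
Conditions: CBr4, PPh3, CH2Cl2, 0 °C
Reagents that add atoms: carbon tetrabromide, BrC(Br)(Br)Br
Why: The Appel reaction converts the primary allylic alcohol into the bromide by SN2 displacement of the oxyphosphonium group without touching the acetate or either alkene geometry.

Step 3
Reactants: 3 (2Z,6E)-8-bromo-3,7-dimethylocta-2,6-dien-1-yl acetate; 4 allylmagnesium bromide
Product: 5 (2Z,6E)-3,7-dimethylundeca-2,6,10-trien-1-ol
Conditions: CH2=CHCH2MgBr (3.5 equiv), THF, −78 → 0 °C; aq NH4Cl
Reagents that add atoms: none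
Why: SN2 coupling of the allyl Grignard reagent at the unhindered primary allylic bromide (Wurtz-type allyl–allyl coupling) installs the terminal vinyl group, and the excess reagent removes the acetate by double addition, leaving the 2Z and 6E alkenes unchanged.

Step 4
Reactants: 5 (2Z,6E)-3,7-dimethylundeca-2,6,10-trien-1-ol; 6 methyl methacrylate
Product: 7 methyl (2E,6E,10Z)-12-hydroxy-2,6,10-trimethyldodeca-2,6,10-trienoate
Conditions: 6 (10 equiv), second-generation Hoveyda–Grubbs catalyst RuCl2(=CH-C6H4-2-Oi-Pr)(H2IMes) (5 mol%; H2IMes = 1,3-dimesitylimidazolidin-2-ylidene), CH2Cl2, 40 °C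
Reagents that add atoms: none
Why: Olefin cross-metathesis of the only monosubstituted alkene with the 1,1-disubstituted acrylate gives the thermodynamically favoured (E)-2-methyl-2-enoate, and the trisubstituted alkenes do not engage the ruthenium carbene.

Step 5
Reactants: 7 methyl (2E,6E,10Z)-12-hydroxy-2,6,10-trimethyldodeca-2,6,10-trienoate
Product: 8 methyl (2E,6E)-9-[(2S,3R)-3-(hydroxymethyl)-2-methyloxiran-2-yl]-2,6-dimethylnona-2,6-dienoate
Conditions: Ti(Oi-Pr)4 (10 mol%), D-(−)-diethyl tartrate (12 mol%), t-BuOOH, 4 Å molecular sieves, CH2Cl2, −20 °C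
Reagents that add atoms: tert-butyl hydroperoxide, CC(C)(C)OO
Why: Katsuki–Sharpless asymmetric epoxidation oxidises only the allylic-alcohol alkene, and D-(−)-tartrate (opposite to the L-(+)-tartrate/nerol → (2S,3R) precedent) gives the cis-epoxide with the quaternary carbon S and the CH carbon R, which fixes both future side-chain stereocentres.

Step 6
Reactants: 8 methyl (2E,6E)-9-[(2S,3R)-3-(hydroxymethyl)-2-methyloxiran-2-yl]-2,6-dimethylnona-2,6-dienoate
Product: 9 methyl (2E,6E)-2,6-dimethyl-9-[(2S,3R)-2-methyl-3-({[(trifluoromethyl)sulfonyl]oxy}methyl)oxiran-2-yl]nona-2,6-dienoate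
Conditions: Tf2O, 2,6-lutidine, CH2Cl2, −78 °C; cold work-up, used at once
Reagents that add atoms: trifluoromethanesulfonic anhydride, O=S(=O)(OS(=O)(=O)C(F)(F)F)C(F)(F)F
Why: O-sulfonylation of the primary alcohol with a hindered pyridine base at low temperature gives the primary triflate without opening the epoxide, and no stereocentre is touched.

Step 7
Reactants: 10 methyl (2R)-oxirane-2-carboxylate (methyl (R)-glycidate); 11 2-methylallylmagnesium chloride
Product: 12 methyl (2R)-2-hydroxy-5-methylhex-5-enoate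
Conditions: CH2=C(CH3)CH2MgCl, CuI (10 mol%), THF, −78 → −40 °C; aq NH4Cl
Reagents that add atoms: none
Why: Copper-catalysed SN2 opening of the glycidic ester at the unsubstituted C3 (organocuprate epoxide opening) outruns addition to the ester at −78 °C and leaves the C2 stereocentre (R) untouched.

Step 8
Reactants: 12 methyl (2R)-2-hydroxy-5-methylhex-5-enoate
Product: 13 methyl (2R)-2-[(tert-butyldimethylsilyl)oxy]-5-methylhex-5-enoate
Conditions: TBSCl, imidazole, DMF, rt
Reagents that add atoms: tert-butyldimethylsilyl chloride, CC(C)(C)[Si](C)(C)Cl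
Why: Corey silylation of the secondary alcohol proceeds at oxygen only, so the stereocentre is retained and later protected from acting as a nucleophile.

Step 9
Reactants: 13 methyl (2R)-2-[(tert-butyldimethylsilyl)oxy]-5-methylhex-5-enoate
Product: 14 methyl (2R)-2-[(tert-butyldimethylsilyl)oxy]-5-oxohexanoate
Conditions: O3, CH2Cl2/MeOH, −78 °C; Me2S
Reagents that add atoms: ozone, [O-][O+]=O
Why: Ozonolysis (Criegee mechanism) with reductive work-up cleaves the 1,1-disubstituted alkene to the methyl ketone without affecting the silyl ether, the ester or the stereocentre.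

Step 10
Reactants: 14 methyl (2R)-2-[(tert-butyldimethylsilyl)oxy]-5-oxohexanoate; 9 methyl (2E,6E)-2,6-dimethyl-9-[(2S,3R)-2-methyl-3-({[(trifluoromethyl)sulfonyl]oxy}methyl)oxiran-2-yl]nona-2,6-dienoate
Product: 17 methyl (2E,6E,10S)-10-{(2S,5R)-5-[(tert-butyldimethylsilyl)oxy]-4-oxo-2,3,4,5,6,7-hexahydro-1-benzofuran-2-yl}-10-hydroxy-2,6-dimethylundeca-2,6-dienoate, via keto diester epoxide 15 (not isolated), via dione enolate 16 (not isolated)
Conditions: LiN(SiMe3)2 (1.0 equiv), THF, −78 °C; 9, −78 °C, 2 h; KOt-Bu (1.05 equiv), −78 → 0 °C; 2,6-di-tert-butyl-4-methylphenol (1.2 equiv), 0 → 45 °C; aq NH4Cl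
Reagents that add atoms: none
Why: Proposed new method: three known reaction types are run in one flask, namely alkylation of the kinetic methyl-side lithium enolate by the primary triflate at −78 °C (closest precedent: carbanion alkylations with 2,3-epoxy triflates), Dieckmann-type intramolecular Claisen condensation of the 5-oxo ester to the cyclohexane-1,3-dione enolate (ring B; closest precedent: KOt-Bu cyclisation of 5-oxoalkanoates), and 5-exo-tet SN2 opening of the cis-epoxide by the enolate oxygen remote from the bulky, electron-withdrawing silyloxy group (ring A; closest precedent: base-induced cyclisation of 2-(2,3-epoxyalkyl)-1,3-diones to 2-(1-hydroxyalkyl)dihydrofurans), so that C5 (R) is carried in from 14, the carbinol carbon (S) keeps its C–O bond, ring C2 becomes S by inversion of the (R)-epoxide carbon, and the phenol buffers the liberated alkoxide so that C5 is not epimerised.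

Step 11
Reactants: 17 methyl (2E,6E,10S)-10-{(2S,5R)-5-[(tert-butyldimethylsilyl)oxy]-4-oxo-2,3,4,5,6,7-hexahydro-1-benzofuran-2-yl}-10-hydroxy-2,6-dimethylundeca-2,6-dienoate
Product: 19 (2E,6E,10S)-10-hydroxy-10-[(2S,5R)-5-hydroxy-4-oxo-2,3,4,5,6,7-hexahydro-1-benzofuran-2-yl]-2,6-dimethylundeca-2,6-dienoic acid, via trimethylstannyl ester 18 (not isolated)
Conditions: Me3SnOH (8 equiv), ClCH2CH2Cl, 80 °C; then HF·pyridine, pyridine/THF, 0 °C → rt
Reagents that add atoms: trimethyltin hydroxide, C[Sn](C)(C)O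
Why: Me3SnOH cleaves the methyl ester by near-neutral acyl–oxygen hydrolysis (Nicolaou protocol) without epimerising the α-silyloxy ketone or opening the vinylogous ester, and HF·pyridine then frees the acid from tin and removes the silyl ether by fluoride-mediated Si–O cleavage, with no stereocentre affected.

## Compound list

1 | neryl acetate, (2Z)-3,7-dimethylocta-2,6-dien-1-yl acetate | CC(C)=CCC/C(C)=C\COC(C)=O | starting material
2 | (2Z,6E)-8-hydroxy-3,7-dimethylocta-2,6-dien-1-yl acetate | OC/C(C)=C/CC/C(C)=C\COC(C)=O | intermediate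
3 | (2Z,6E)-8-bromo-3,7-dimethylocta-2,6-dien-1-yl acetate | BrC/C(C)=C/CC/C(C)=C\COC(C)=O | intermediate
4 | allylmagnesium bromide | C=CC[Mg]Br | starting material
5 | (2Z,6E)-3,7-dimethylundeca-2,6,10-trien-1-ol | C=CCC/C(C)=C/CC/C(C)=C\CO | intermediate
6 | methyl methacrylate | C=C(C)C(=O)OC | starting material
7 | methyl (2E,6E,10Z)-12-hydroxy-2,6,10-trimethyldodeca-2,6,10-trienoate | COC(=O)/C(C)=C/CC/C(C)=C/CC/C(C)=C\CO | intermediate
8 | methyl (2E,6E)-9-[(2S,3R)-3-(hydroxymethyl)-2-methyloxiran-2-yl]-2,6-dimethylnona-2,6-dienoate | COC(=O)/C(C)=C/CC/C(C)=C/CC[C@]1(C)O[C@@H]1CO | intermediate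
9 | methyl (2E,6E)-2,6-dimethyl-9-[(2S,3R)-2-methyl-3-({[(trifluoromethyl)sulfonyl]oxy}methyl)oxiran-2-yl]nona-2,6-dienoate | COC(=O)/C(C)=C/CC/C(C)=C/CC[C@]1(C)O[C@@H]1COS(=O)(=O)C(F)(F)F | intermediate
10 | methyl (2R)-oxirane-2-carboxylate | COC(=O)[C@H]1CO1 | starting material
11 | 2-methylallylmagnesium chloride | CC(=C)C[Mg]Cl | starting material
12 | methyl (2R)-2-hydroxy-5-methylhex-5-enoate | COC(=O)[C@H](O)CCC(C)=C | intermediate
13 | methyl (2R)-2-[(tert-butyldimethylsilyl)oxy]-5-methylhex-5-enoate | COC(=O)[C@H](O[Si](C)(C)C(C)(C)C)CCC(C)=C | intermediate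
14 | methyl (2R)-2-[(tert-butyldimethylsilyl)oxy]-5-oxohexanoate | COC(=O)[C@H](O[Si](C)(C)C(C)(C)C)CCC(C)=O | intermediate
15 | methyl (2R)-2-[(tert-butyldimethylsilyl)oxy]-7-{(2R,3S)-3-[(3E,7E)-9-methoxy-4,8-dimethyl-9-oxonona-3,7-dien-1-yl]-3-methyloxiran-2-yl}-5-oxoheptanoate | COC(=O)[C@H](O[Si](C)(C)C(C)(C)C)CCC(=O)CC[C@H]1O[C@@]1(C)CC/C=C(\C)CC/C=C(\C)C(=O)OC | intermediate (not isolated)
16 | (4R)-4-[(tert-butyldimethylsilyl)oxy]-2-({(2R,3S)-3-[(3E,7E)-9-methoxy-4,8-dimethyl-9-oxonona-3,7-dien-1-yl]-3-methyloxiran-2-yl}methyl)cyclohexane-1,3-dione, potassium enolate in the flask, enol form drawn | O=C1[C@H](O[Si](C)(C)C(C)(C)C)CCC(O)=C1C[C@H]2O[C@@]2(C)CC/C=C(\C)CC/C=C(\C)C(=O)OC | intermediate (not isolated)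
17 | methyl (2E,6E,10S)-10-{(2S,5R)-5-[(tert-butyldimethylsilyl)oxy]-4-oxo-2,3,4,5,6,7-hexahydro-1-benzofuran-2-yl}-10-hydroxy-2,6-dimethylundeca-2,6-dienoate | C/C(=C\CC[C@](C)(O)[C@@H]1CC2=C(CC[C@@H](O[Si](C)(C)C(C)(C)C)C2=O)O1)CC/C=C(\C)C(=O)OC | intermediate
18 | trimethylstannyl (2E,6E,10S)-10-{(2S,5R)-5-[(tert-butyldimethylsilyl)oxy]-4-oxo-2,3,4,5,6,7-hexahydro-1-benzofuran-2-yl}-10-hydroxy-2,6-dimethylundeca-2,6-dienoate | C/C(=C\CC[C@](C)(O)[C@@H]1CC2=C(CC[C@@H](O[Si](C)(C)C(C)(C)C)C2=O)O1)CC/C=C(\C)C(=O)O[Sn](C)(C)C | intermediate (not isolated)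
19 | (2E,6E,10S)-10-hydroxy-10-[(2S,5R)-5-hydroxy-4-oxo-2,3,4,5,6,7-hexahydro-1-benzofuran-2-yl]-2,6-dimethylundeca-2,6-dienoic acid | C/C(=C\CC[C@](C)(O)[C@@H]1CC2=C(CC[C@@H](O)C2=O)O1)CC/C=C(\C)C(=O)O | target

## Step count and risks

Total steps: 11. Longest linear sequence: 8 steps (1–6, 10, 11) from neryl acetate.

Step 10 is the most likely to fail. The kinetic enolate of 14 may cyclise on its own ester or be O-alkylated before it is C-alkylated. The ketone enolate of 15 may attack the epoxide before the Claisen closure. The wrong enolate oxygen of 16 may close the ring, and C5 may epimerise under base. The fallback removes the C5 oxygen from the ring-forming sequence and sets out from 9. The same one-flask protocol is run with the lithium enolate of commercial methyl 5-oxohexanoate F1 in place of 14. Alkylation gives keto diester F2, and KOt-Bu closes the symmetric dione enolate F3, whose two enolate oxygens are equivalent, so neither the regiochemical nor the epimerisation question arises. Epoxide opening gives the 5-deoxy bicycle F4. The C5 hydroxyl is then introduced under reagent control. LiN(i-Pr)2 (2.2 equiv, THF, −78 °C) forms the tertiary alkoxide and the kinetic cross-conjugated enolate at C5, and an enantiopure (camphorsulfonyl)oxaziridine (Davis hydroxylation) gives hydroxy ester F5. The oxaziridine enantiomer that gives 5R is fixed in a pilot run, and the C5 epimers are separable diastereomers. Me3SnOH hydrolysis of F5 comes back to the route at 19.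

Step 6 is the second risk. The triflate of a 3,3-disubstituted 2,3-epoxy alcohol can ionise with participation of the epoxide oxygen, and its clean C-alkylation by a ketone enolate is not assured. The fallback sets out from 14 and 8 and replaces the triflate alkylation by a reductive alkylation. Compound 14 alone is cyclised with KOt-Bu (THF, 0 °C) to (4R)-4-[(tert-butyldimethylsilyl)oxy]cyclohexane-1,3-dione F6. Compound 8 is oxidised (SO3·pyridine, DMSO, i-Pr2NEt) to epoxy aldehyde F7. An organocatalytic three-component reductive alkylation (L-proline, Hantzsch ester, CH2Cl2, 0 °C; Knoevenagel condensation then transfer hydrogenation) joins F6 and F7 at C2 of the dione. This comes back to the route at 16 in its neutral form, and K2CO3 added to the same flask triggers the epoxide opening to 17.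

Step 7 is the third risk, because the allylic Grignard reagent may add to the ester faster than the cuprate opens the epoxide. The fallback sets out from 10 and forms the C3–C4 bond by a radical reaction. LiI and AcOH in THF open the epoxide at C3 to methyl (2S)-2-hydroxy-3-iodopropanoate F8. TBSCl and imidazole give methyl (2S)-2-[(tert-butyldimethylsilyl)oxy]-3-iodopropanoate F9. Keck allylation with tributyl(2-methylallyl)stannane and AIBN (benzene, 80 °C) then comes back to the route at 13 without any organometallic near the ester.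

Further compounds
F1 | step 10 | methyl 5-oxohexanoate | COC(=O)CCCC(C)=O
F2 | step 10 | methyl 7-{(2R,3S)-3-[(3E,7E)-9-methoxy-4,8-dimethyl-9-oxonona-3,7-dien-1-yl]-3-methyloxiran-2-yl}-5-oxoheptanoate | COC(=O)CCCC(=O)CC[C@H]1O[C@@]1(C)CC/C=C(\C)CC/C=C(\C)C(=O)OC
F3 | step 10 | 2-({(2R,3S)-3-[(3E,7E)-9-methoxy-4,8-dimethyl-9-oxonona-3,7-dien-1-yl]-3-methyloxiran-2-yl}methyl)cyclohexane-1,3-dione, enol form drawn | O=C1CCCC(O)=C1C[C@H]2O[C@@]2(C)CC/C=C(\C)CC/C=C(\C)C(=O)OC
F4 | step 10 | methyl (2E,6E,10S)-10-hydroxy-2,6-dimethyl-10-[(2S)-4-oxo-2,3,4,5,6,7-hexahydro-1-benzofuran-2-yl]undeca-2,6-dienoate | C/C(=C\CC[C@](C)(O)[C@@H]1CC2=C(CCCC2=O)O1)CC/C=C(\C)C(=O)OC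
F5 | step 10 | methyl (2E,6E,10S)-10-hydroxy-10-[(2S,5R)-5-hydroxy-4-oxo-2,3,4,5,6,7-hexahydro-1-benzofuran-2-yl]-2,6-dimethylundeca-2,6-dienoate | C/C(=C\CC[C@](C)(O)[C@@H]1CC2=C(CC[C@@H](O)C2=O)O1)CC/C=C(\C)C(=O)OC
F6 | step 6 | (4R)-4-[(tert-butyldimethylsilyl)oxy]cyclohexane-1,3-dione | O=C1CC(=O)[C@H](O[Si](C)(C)C(C)(C)C)CC1
F7 | step 6 | methyl (2E,6E)-9-[(2S,3S)-3-formyl-2-methyloxiran-2-yl]-2,6-dimethylnona-2,6-dienoate | COC(=O)/C(C)=C/CC/C(C)=C/CC[C@]1(C)O[C@@H]1C=O
F8 | step 7 | methyl (2S)-2-hydroxy-3-iodopropanoate | COC(=O)[C@H](O)CI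
F9 | step 7 | methyl (2S)-2-[(tert-butyldimethylsilyl)oxy]-3-iodopropanoate | COC(=O)[C@H](O[Si](C)(C)C(C)(C)C)CI
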